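**Strategy.** The route rests on the C11–C12 bond between the decalin (rings A/B) and the side chain. C13 bears two oxygenated methylene arms (C12, C16) and the C13=C14–C15 enoate, so the side chain is a 2-substituted allyl unit. A nickel-catalysed reductive coupling joins the C11 iodide of the complete bicyclic core with a symmetrical bis(allylic acetate). Either arm ionises to one η3-allyl (C12–C13–C14) whose ester lies syn. C–C bond formation at its CH2 terminus makes C11–C12, fixes the 13Z geometry and leaves the other arm as the C16 acetate. The core comes from an auxiliary-controlled Mn(III) radical bicyclisation.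

Key step: step 11

Convention: locants follow labdane numbering (C20 = methyl on C10, C19 = axial carbon on C4, C17 = exocyclic methylene carbon on C8); the compounds belong to the ent series, and CIP descriptors are given with these locants.
Assumption: for the α-methyl substrate of step 5, the (1S,2R,5S)-(+)-8-phenylmenthyl ester is taken to shield the face of the C4 radical that leads to the ent series (the (−)-auxiliary being associated with the normal podocarpate series); if the sense is the reverse, the enantiomeric auxiliary is used and nothing else changes.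

**Step 1**
Reactants: 1 geranyl acetate
Product: 2 (2E,6E)-8-hydroxy-3,7-dimethylocta-2,6-dien-1-yl acetate
Conditions: SeO2 (cat.), t-BuOOH, salicylic acid (cat.), CH2Cl2, rt
Reagents that add atoms: tert-butyl hydroperoxide, CC(C)(C)OO
Why: Sharpless–Umbreit allylic oxidation (ene reaction, then [2,3]-shift) should hydroxylate the (E)-methyl of the electron-rich terminal trisubstituted alkene and leave the acetate-deactivated 2,3-alkene alone.

**Step 2**
Reactants: 2 (2E,6E)-8-hydroxy-3,7-dimethylocta-2,6-dien-1-yl acetate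
Product: 3 (2E,6E)-8-bromo-3,7-dimethylocta-2,6-dien-1-yl acetate
Conditions: CBr4, PPh3, CH2Cl2, 0 °C
Reagents that add atoms: carbon tetrabromide, BrC(Br)(Br)Br
Why: Appel bromination of the primary allylic alcohol by SN2 on the alkoxyphosphonium ion should proceed without allylic transposition or loss of alkene geometry at 0 °C.

**Step 3**
Reactants: 4 (+)-8-phenylmenthol; 5 ethyl 2-methyl-3-oxobutanoate
Product: 6 (1S,2R,5S)-8-phenylmenthyl 2-methyl-3-oxobutanoate
Conditions: DMAP (cat.), toluene, reflux (−EtOH)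
Reagents that add atoms: none
Why: DMAP-catalysed transesterification of a β-keto ester (via the acylketene) is driven by distillation of ethanol and does not touch the stereocentres of the auxiliary.

**Step 4**
Reactants: 6 (1S,2R,5S)-8-phenylmenthyl 2-methyl-3-oxobutanoate; 3 (2E,6E)-8-bromo-3,7-dimethylocta-2,6-dien-1-yl acetate
Product: 8 (1S,2R,5S)-8-phenylmenthyl (6E,10E)-12-acetoxy-2,6,10-trimethyl-3-oxododeca-6,10-dienoate, via dilithio dianion 7 (not isolated)
Conditions: LDA (2.05 equiv), THF, 0 °C; then 3, −78 → 0 °C; AcOH quench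
Reagents that add atoms: none
Why: Weiler dianion alkylation, in which the more basic γ-carbanion of the dienediolate should displace the allylic bromide (SN2, alkene geometry retained) faster than it attacks the acetate.

**Step 5**
Reactants: 8 (1S,2R,5S)-8-phenylmenthyl (6E,10E)-12-acetoxy-2,6,10-trimethyl-3-oxododeca-6,10-dienoate
Product: 9 (1S,2R,5S)-8-phenylmenthyl (4S,5S,9R,10R)-11-acetoxy-3-oxo-12,13,14,15,16-pentanorlabd-8(17)-en-19-oate
Conditions: Mn(OAc)3·2H2O (2.2 equiv), Cu(OAc)2·H2O (1 equiv, regenerated), degassed AcOH, rt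
Reagents that add atoms: none
Why: Mn(III)-based oxidative radical polyene cyclisation (Snider type), in which the phenyl shield of the auxiliary selects the face of the C4 α-keto ester radical, two 6-endo closures through chair–chair transition states of the (E,E)-diene set the axial C4 ester (cis to C20), the 5,10-trans fusion and the equatorial C9–CH2OAc, and Cu(II) oxidises the tertiary C8 radical to the exocyclic C8=C17 alkene.

**Step 6**
Reactants: 9 (1S,2R,5S)-8-phenylmenthyl (4S,5S,9R,10R)-11-acetoxy-3-oxo-12,13,14,15,16-pentanorlabd-8(17)-en-19-oate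
Product: 10 the C3 p-toluenesulfonylhydrazone of 9
Conditions: TsNHNH2, MeOH, 60 °C
Reagents that add atoms: p-toluenesulfonyl hydrazide, Cc1ccc(cc1)S(=O)(=O)NN
Why: hydrazone condensation at the only ketone, whose quaternary C4 neighbour cannot epimerise and whose hindered ester cannot close to a pyrazolone with the weakly nucleophilic sulfonamide nitrogen.

**Step 7**
Reactants: 10 the C3 p-toluenesulfonylhydrazone of 9
Product: 12 (1S,2R,5S)-8-phenylmenthyl (4R,5S,9R,10R)-11-acetoxy-12,13,14,15,16-pentanorlabd-8(17)-en-19-oate, via N-boryl tosylhydrazine 11 (not isolated)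
Conditions: catecholborane, CHCl3, 0 °C → rt; then NaOAc·3H2O, reflux
Reagents that add atoms: none
Why: Kabalka reduction (hydroboration of C=N, then acetate-induced loss of sulfinate and of N2 from the diazene) should give the C3 methylene without acid, so the exocyclic alkene and both esters survive.

**Step 8**
Reactants: 12 (1S,2R,5S)-8-phenylmenthyl (4R,5S,9R,10R)-11-acetoxy-12,13,14,15,16-pentanorlabd-8(17)-en-19-oate
Product: 13 (4R,5S,9R,10R)-12,13,14,15,16-pentanorlabd-8(17)-ene-11,19-diol
Conditions: LiAlH4, THF, reflux; Fieser work-up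
Reagents that add atoms: none
Why: hydride reduction should cleave the hindered axial ester to the C19 carbinol (auxiliary 4 recovered) and the acetate to the C11 alcohol without touching any stereocentre.

**Step 9**
Reactants: 13 (4R,5S,9R,10R)-12,13,14,15,16-pentanorlabd-8(17)-ene-11,19-diol
Product: 14 (4R,5S,9R,10R)-11-iodo-12,13,14,15,16-pentanorlabd-8(17)-en-19-ol
Conditions: I2, PPh3, imidazole, toluene–MeCN, 60 °C
Reagents that add atoms: iodine, II
Why: Appel-type (Garegg–Samuelsson) iodination, in which only the β-branched C11 oxyphosphonium ion should undergo SN2 by iodide, the neopentyl C19 oxyphosphonium ion being inert and hydrolysed back to the alcohol on work-up.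

**Step 10**
Reactants: 15 1,3-diacetoxyacetone; 16 tert-butyl (triphenylphosphoranylidene)acetate
Product: 17 tert-butyl 4-acetoxy-3-(acetoxymethyl)but-2-enoate
Conditions: toluene, 80 °C
Reagents that add atoms: none
Why: Wittig olefination of an activated ketone with a stabilised ylide, with no geometry issue because the ketone is symmetrical.

**Step 11**
Reactants: 14 (4R,5S,9R,10R)-11-iodo-12,13,14,15,16-pentanorlabd-8(17)-en-19-ol; 17 tert-butyl 4-acetoxy-3-(acetoxymethyl)but-2-enoate
Product: 18 tert-butyl (4R,5S,9R,10S,13Z)-16-acetoxy-19-hydroxylabda-8(17),13-dien-15-oate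
Conditions: NiCl2·glyme (10 mol %), 4,4′,4″-tri-tert-butyl-2,2′:6′,2″-terpyridine (10 mol %), Zn dust (2.5 equiv), 17 (3 equiv), DMA–THF, 40 °C
Reagents that add atoms: none
Why: Ni(0) should ionise either diastereotopic acetoxymethyl arm of 17 to the same η3-allylnickel acetate spanning C12–C13–C14, which equilibrates by η3–η1–η3 through the C14-bound form to the isomer with the tert-butyl ester syn; Ni(I) abstracts iodine from 14, the primary C11 radical is captured at nickel, reductive elimination at the unsubstituted CH2 terminus forms C11–C12, and Zn returns Ni(0). The closest known reaction type is the nickel-catalysed reductive (cross-electrophile) allylation of alkyl halides with allylic acetates, and the site of bond formation follows nickel-catalysed alkyl couplings of γ-halo enoates, which react at the terminus remote from the carbonyl. No ring is closed and no stereocentre is formed; the element set is the C13=C14 geometry, controlled by the syn preference of the ester in the allyl (ester cis to the C16 arm and trans to the new C12 chain, hence 13Z). The step needs site selectivity (C12 over C14, secured by sterics and retained conjugation), mono-substitution (secured by the excess of 17) and chemoselectivity (the free C19 hydroxyl, the C8=C17 methylene and both esters are inert in this radical/nickel manifold, and the homoallylic C11 radical should be trapped faster than it can close onto C8).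

**Step 12**
Reactants: 18 tert-butyl (4R,5S,9R,10S,13Z)-16-acetoxy-19-hydroxylabda-8(17),13-dien-15-oate
Product: 20 (4R,5S,9R,10S,13Z)-16-acetoxy-19-hydroxylabda-8(17),13-dien-15-oic acid, via bis(trimethylsilyl) derivative 19 (not isolated)
Conditions: TMSOTf (3 equiv), 2,6-lutidine (4 equiv), CH2Cl2, 0 °C; then MeOH, aq citric acid (pH 4)
Reagents that add atoms: none
Why: TMSOTf/2,6-lutidine should convert the tert-butyl ester into the silyl ester with loss of isobutene (and silylate C19–OH) without protic acid, so the C8=C17 methylene and the allylic acetate survive, and the mild aqueous methanol work-up removes both silyl groups.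

**Compound list**
1 | geranyl acetate, (2E)-3,7-dimethylocta-2,6-dien-1-yl acetate | CC(C)=CCC/C(C)=C/COC(C)=O | starting material
2 | (2E,6E)-8-hydroxy-3,7-dimethylocta-2,6-dien-1-yl acetate | OC/C(C)=C/CC/C(C)=C/COC(C)=O | intermediate
3 | (2E,6E)-8-bromo-3,7-dimethylocta-2,6-dien-1-yl acetate | BrC/C(C)=C/CC/C(C)=C/COC(C)=O | intermediate
4 | (+)-8-phenylmenthol, (1S,2R,5S)-5-methyl-2-(2-phenylpropan-2-yl)cyclohexan-1-ol | O[C@H]1C[C@@H](C)CC[C@@H]1C(C)(C)c1ccccc1 | starting material
5 | ethyl 2-methyl-3-oxobutanoate | CCOC(=O)C(C)C(C)=O | starting material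
6 | (1S,2R,5S)-8-phenylmenthyl 2-methyl-3-oxobutanoate (C2 epimers) | CC(=O)C(C)C(=O)O[C@H]1C[C@@H](C)CC[C@@H]1C(C)(C)c1ccccc1 | intermediate
7 | dilithium dienediolate (dianion) of 6 | [Li+].[Li+].C=C([O-])C(C)=C([O-])O[C@H]1C[C@@H](C)CC[C@@H]1C(C)(C)c1ccccc1 | intermediate
8 | (1S,2R,5S)-8-phenylmenthyl (6E,10E)-12-acetoxy-2,6,10-trimethyl-3-oxododeca-6,10-dienoate (C2 epimers) | CC(=O)OC/C=C(C)/CC/C=C(C)/CCC(=O)C(C)C(=O)O[C@H]1C[C@@H](C)CC[C@@H]1C(C)(C)c1ccccc1 | intermediate
9 | (1S,2R,5S)-8-phenylmenthyl (4S,5S,9R,10R)-11-acetoxy-3-oxo-12,13,14,15,16-pentanorlabd-8(17)-en-19-oate (trans-decalin; axial ester cis to C20; equatorial CH2OAc on C9) | C=C1CC[C@@H]2[C@](C)(C(=O)O[C@H]3C[C@@H](C)CC[C@@H]3C(C)(C)c3ccccc3)C(=O)CC[C@@]2(C)[C@@H]1COC(C)=O | intermediate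
10 | C3 p-toluenesulfonylhydrazone of 9 | C=C1CC[C@@H]2[C@](C)(C(=O)O[C@H]3C[C@@H](C)CC[C@@H]3C(C)(C)c3ccccc3)C(=NNS(=O)(=O)c3ccc(C)cc3)CC[C@@]2(C)[C@@H]1COC(C)=O | intermediate
11 | N-(1,3,2-benzodioxaborol-2-yl)-N′-tosylhydrazine at C3 (C3 configuration open) | C=C1CC[C@@H]2[C@](C)(C(=O)O[C@H]3C[C@@H](C)CC[C@@H]3C(C)(C)c3ccccc3)C(N(NS(=O)(=O)c3ccc(C)cc3)B3Oc4ccccc4O3)CC[C@@]2(C)[C@@H]1COC(C)=O | intermediate
12 | (1S,2R,5S)-8-phenylmenthyl (4R,5S,9R,10R)-11-acetoxy-12,13,14,15,16-pentanorlabd-8(17)-en-19-oate | C=C1CC[C@@H]2[C@](C)(C(=O)O[C@H]3C[C@@H](C)CC[C@@H]3C(C)(C)c3ccccc3)CCC[C@@]2(C)[C@@H]1COC(C)=O | intermediate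
13 | (4R,5S,9R,10R)-12,13,14,15,16-pentanorlabd-8(17)-ene-11,19-diol | C=C1CC[C@@H]2[C@](C)(CO)CCC[C@@]2(C)[C@@H]1CO | intermediate
14 | (4R,5S,9R,10R)-11-iodo-12,13,14,15,16-pentanorlabd-8(17)-en-19-ol | C=C1CC[C@@H]2[C@](C)(CO)CCC[C@@]2(C)[C@@H]1CI | intermediate
15 | 1,3-diacetoxyacetone | CC(=O)OCC(=O)COC(C)=O | starting material
16 | tert-butyl (triphenylphosphoranylidene)acetate | CC(C)(C)OC(=O)C=P(c1ccccc1)(c1ccccc1)c1ccccc1 | starting material
17 | tert-butyl 4-acetoxy-3-(acetoxymethyl)but-2-enoate | CC(=O)OCC(COC(C)=O)=CC(=O)OC(C)(C)C | intermediate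
18 | tert-butyl (4R,5S,9R,10S,13Z)-16-acetoxy-19-hydroxylabda-8(17),13-dien-15-oate | C=C1CC[C@@H]2[C@](C)(CO)CCC[C@@]2(C)[C@@H]1CC/C(=C/C(=O)OC(C)(C)C)COC(C)=O | intermediate
19 | trimethylsilyl (4R,5S,9R,10S,13Z)-16-acetoxy-19-(trimethylsilyloxy)labda-8(17),13-dien-15-oate | C=C1CC[C@@H]2[C@](C)(CO[Si](C)(C)C)CCC[C@@]2(C)[C@@H]1CC/C(=C/C(=O)O[Si](C)(C)C)COC(C)=O | intermediate
20 | (4R,5S,9R,10S,13Z)-16-acetoxy-19-hydroxylabda-8(17),13-dien-15-oic acid (CNP0136049.1) | C=C1CC[C@@H]2[C@](C)(CO)CCC[C@@]2(C)[C@@H]1CC/C(=C/C(=O)O)COC(C)=O | target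

**Step count.** Total: 12 steps. Longest linear sequence: 10 steps (1, 2, 4, 5, 6, 7, 8, 9, 11, 12 from geranyl acetate).

**Steps most likely to fail**

Step 11. The allylnickel may not hold the ester syn cleanly, which would erode the C13=C14 geometry, and the remaining acetate of the product may be substituted a second time or lost reductively. The fallback sets out from 14, locks the geometry in a butenolide ring and comes back to the route at 20. Iodide 14 would be silylated (TBSCl, imidazole, DMF) to the 19-O-TBS iodide F1 and converted with Zn dust/LiCl in THF into the alkylzinc iodide F2. F2 would be coupled (NiCl2·glyme/pybox, DMA, 0 °C, Negishi conditions as used for γ-halo enoates) at the exocyclic CH2 of commercial 4-(bromomethyl)furan-2(5H)-one to give the 19-O-TBS 15,16-butenolide F3. Saponification (KOH, THF–H2O) would give the potassium (Z)-16-hydroxy carboxylate F4, which is alkylated at once with phenacyl bromide in DMF to the (Z)-16-hydroxy phenacyl ester F5. Acetylation (Ac2O, pyridine, 0 °C) would give the 16-acetoxy phenacyl ester F6, Zn/AcOH the 19-O-TBS acid F7, and HF·pyridine in THF the target 20.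

Step 5. The auxiliary may discriminate the faces of the α-methyl-substituted C4 radical poorly, and the monocyclic radical may be oxidised before the second ring closes. The fallback sets out from (−)-8-phenylmenthol F14 and 3, methylates after cyclisation and comes back at 13. Alcohol F14 and 2,2,6-trimethyl-4H-1,3-dioxin-4-one (xylene, 140 °C) would give (1R,2S,5R)-8-phenylmenthyl acetoacetate F8. Its dilithio dianion F9 (LDA, THF) would be alkylated with 3 to the α-unsubstituted keto ester F10. Mn(OAc)3/Cu(OAc)2 with Yb(OTf)3 in CF3CH2OH at 0 °C, where the chelated unsubstituted radical is better shielded and the sense of induction is taken to be opposite to that in step 5 (hence the (−)-auxiliary for the same ent core), would give the bicyclic 4-H β-keto ester F11. C-Methylation (K2CO3, MeI, acetone) from the face opposite C20 then gives the axial ester F15, which is carried to 13 as in steps 6–8.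

Step 9. The two primary hydroxyls may not be told apart cleanly at the temperature the hindered C11 displacement needs, and E2 toward the 8(17),9(11)-diene may compete. The fallback sets out from 12, differentiates the two oxygens before the reduction and comes back at 14. Methanolysis (K2CO3, MeOH, rt) would remove only the acetate and give the 11-hydroxy phenylmenthyl ester F12. Iodination of its single hydroxyl (I2, PPh3, imidazole, 40 °C) would give the 11-iodo phenylmenthyl ester F13. DIBAL-H (toluene, −78 → 0 °C) would then reduce the ester to the carbinol without touching the iodide, giving 14.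

**Further compounds**
F1 | step 11 | (4R,5S,9R,10R)-19-(tert-butyldimethylsilyloxy)-11-iodo-12,13,14,15,16-pentanorlabd-8(17)-ene | C=C1CC[C@@H]2[C@](C)(CO[Si](C)(C)C(C)(C)C)CCC[C@@]2(C)[C@@H]1CI
F2 | step 11 | alkylzinc iodide of F1 (Zn at C11) | C=C1CC[C@@H]2[C@](C)(CO[Si](C)(C)C(C)(C)C)CCC[C@@]2(C)[C@@H]1C[Zn]I
F3 | step 11 | 19-(tert-butyldimethylsilyloxy)labda-8(17),13-dien-15,16-olide (4-substituted furan-2(5H)-one) | C=C1CC[C@@H]2[C@](C)(CO[Si](C)(C)C(C)(C)C)CCC[C@@]2(C)[C@@H]1CCC1=CC(=O)OC1
F4 | step 11 | potassium (13Z)-16-hydroxy-19-(tert-butyldimethylsilyloxy)labda-8(17),13-dien-15-oate | [K+].C=C1CC[C@@H]2[C@](C)(CO[Si](C)(C)C(C)(C)C)CCC[C@@]2(C)[C@@H]1CC/C(CO)=C/C(=O)[O-]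
F5 | step 11 | phenacyl (13Z)-16-hydroxy-19-(tert-butyldimethylsilyloxy)labda-8(17),13-dien-15-oate | C=C1CC[C@@H]2[C@](C)(CO[Si](C)(C)C(C)(C)C)CCC[C@@]2(C)[C@@H]1CC/C(CO)=C/C(=O)OCC(=O)c1ccccc1
F6 | step 11 | phenacyl (13Z)-16-acetoxy-19-(tert-butyldimethylsilyloxy)labda-8(17),13-dien-15-oate | C=C1CC[C@@H]2[C@](C)(CO[Si](C)(C)C(C)(C)C)CCC[C@@]2(C)[C@@H]1CC/C(COC(C)=O)=C/C(=O)OCC(=O)c1ccccc1
F7 | step 11 | (13Z)-16-acetoxy-19-(tert-butyldimethylsilyloxy)labda-8(17),13-dien-15-oic acid | C=C1CC[C@@H]2[C@](C)(CO[Si](C)(C)C(C)(C)C)CCC[C@@]2(C)[C@@H]1CC/C(COC(C)=O)=C/C(=O)O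
F8 | step 5 | (1R,2S,5R)-8-phenylmenthyl 3-oxobutanoate | CC(=O)CC(=O)O[C@@H]1C[C@H](C)CC[C@H]1C(C)(C)c1ccccc1
F9 | step 5 | dilithium dienediolate (dianion) of F8 | [Li+].[Li+].C=C([O-])C=C([O-])O[C@@H]1C[C@H](C)CC[C@H]1C(C)(C)c1ccccc1
F10 | step 5 | (1R,2S,5R)-8-phenylmenthyl (6E,10E)-12-acetoxy-6,10-dimethyl-3-oxododeca-6,10-dienoate | CC(=O)OC/C=C(C)/CC/C=C(C)/CCC(=O)CC(=O)O[C@@H]1C[C@H](C)CC[C@H]1C(C)(C)c1ccccc1
F11 | step 5 | (1R,2S,5R)-8-phenylmenthyl (5,9,10 as in 9)-11-acetoxy-3-oxo-12,13,14,15,16,18-hexanorlabd-8(17)-en-19-oate (C4–H, enolisable, configuration open) | C=C1CC[C@@H]2C(C(=O)O[C@@H]3C[C@H](C)CC[C@H]3C(C)(C)c3ccccc3)C(=O)CC[C@@]2(C)[C@@H]1COC(C)=O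
F12 | step 9 | (1S,2R,5S)-8-phenylmenthyl (4R,5S,9R,10R)-11-hydroxy-12,13,14,15,16-pentanorlabd-8(17)-en-19-oate | C=C1CC[C@@H]2[C@](C)(C(=O)O[C@H]3C[C@@H](C)CC[C@@H]3C(C)(C)c3ccccc3)CCC[C@@]2(C)[C@@H]1CO
F13 | step 9 | (1S,2R,5S)-8-phenylmenthyl (4R,5S,9R,10R)-11-iodo-12,13,14,15,16-pentanorlabd-8(17)-en-19-oate | C=C1CC[C@@H]2[C@](C)(C(=O)O[C@H]3C[C@@H](C)CC[C@@H]3C(C)(C)c3ccccc3)CCC[C@@]2(C)[C@@H]1CI
F14 | step 5 | (−)-8-phenylmenthol, (1R,2S,5R)-5-methyl-2-(2-phenylpropan-2-yl)cyclohexan-1-ol | O[C@@H]1C[C@H](C)CC[C@H]1C(C)(C)c1ccccc1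
F15 | step 5 | (1R,2S,5R)-8-phenylmenthyl (4S,5S,9R,10R)-11-acetoxy-3-oxo-12,13,14,15,16-pentanorlabd-8(17)-en-19-oate | C=C1CC[C@@H]2[C@](C)(C(=O)O[C@@H]3C[C@H](C)CC[C@H]3C(C)(C)c3ccccc3)C(=O)CC[C@@]2(C)[C@@H]1COC(C)=O
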